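**Plan**

1. Ring A is the benzene ring with the ether oxygen at C1, the chain at C3 and OH at C5. Ring B is the ring with the ether oxygen at C1, OH at C2 and C6 and the chain at C4. Retrosynthetic cuts, in order: the three phenol O–H as O–CH3; the chain bond between the second and third carbon counted from ring B, as a C=C, which opens the 20-membered ring; the ring A C(aryl)–CH2 bond; the ether O–C(ring A) bond.
2. Enabling feature: ring B with its first three chain carbons is the allylbenzene unit of commercial 4-allyl-2,6-dimethoxyphenol 1, and the bond to be made is the outer bond of that allyl group. The rest of the bridge is an unbranched, unfunctionalised polymethylene chain, so ring-closing olefin metathesis of an allyl/undec-10-enyl diene closes the macrocycle there and hydrogenation removes the alkene. The diaryl ether oxygen (meta on ring A, para on ring B) is the hinge that lets the twelve-carbon bridge span both rings without strain.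
3. Forward: Ullmann etherification of 1 with 3,5-dibromoanisole 2 gives bromo diaryl ether 3. Negishi coupling with zinc reagent 5, made in the flask from 11-bromoundec-1-ene 4, gives diene 6. Metathesis closes the only new ring (7); hydrogenation (8) and BBr3 demethylation give target 9.
4. Stereochemistry: the target has no stereocentre. The E/Z geometry of alkene 7 is not controlled and is erased in step 4.

Key step: step 3

**Route**

Step 1
Reactants: 1 4-allyl-2,6-dimethoxyphenol; 2 3,5-dibromoanisole (1,3-dibromo-5-methoxybenzene)
Product: 3 5-allyl-2-(3-bromo-5-methoxyphenoxy)-1,3-dimethoxybenzene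
Conditions: CuI (10 mol %), picolinic acid (20 mol %), K3PO4 (2 equiv), DMSO, 90 °C, argon; 3,5-dibromoanisole in threefold excess
Reagents that add atoms: none
Why: Ullmann-type copper-catalysed diaryl ether synthesis, in which the CuI–picolinic acid system is the one suited to hindered 2,6-disubstituted phenols, the excess of the symmetrical dibromide should hold the reaction at mono-substitution, and K3PO4 is too weak a base to move the allyl double bond into conjugation.

Step 2
Reactants: 3 5-allyl-2-(3-bromo-5-methoxyphenoxy)-1,3-dimethoxybenzene; 4 11-bromoundec-1-ene
Product: 6 5-allyl-1,3-dimethoxy-2-[3-methoxy-5-(undec-10-en-1-yl)phenoxy]benzene, via undec-10-enylzinc bromide 5 (not isolated)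
Conditions: 4, Zn dust (activated with BrCH2CH2Br and Me3SiCl), LiCl, THF, 50 °C; then 3, Pd(OAc)2 (2 mol %), SPhos (4 mol %), THF, 25 to 50 °C
Reagents that add atoms: none
Why: Negishi sp3–sp2 cross-coupling, in which LiCl-promoted zinc insertion turns the primary bromide into the alkylzinc bromide, this transmetalates to the arylpalladium bromide formed from the aryl bromide and zerovalent palladium, and the bulky biarylphosphine should make reductive elimination faster than beta-hydride elimination while the ethers and both terminal alkenes stay inert to the organozinc.

Step 3
Reactants: 6 5-allyl-1,3-dimethoxy-2-[3-methoxy-5-(undec-10-en-1-yl)phenoxy]benzene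
Product: 7 tri-O-methyl macrocyclic alkene (ring B–CH2–CH=CH–(CH2)9–ring A; E/Z mixture)
Conditions: second-generation Grubbs catalyst (H2IMes)(PCy3)Cl2Ru=CHPh (two portions of 2.5 mol %), 1,4-benzoquinone (10 mol %), CH2Cl2 (1 mM), 40 °C, argon sparge
Reagents that add atoms: none
Why: The ruthenium benzylidene is exchanged onto one of the two monosubstituted terminal alkenes of the diene by [2+2] cycloaddition and cycloreversion, the resulting ruthenium alkylidene adds to the other terminal alkene of the same molecule to give a ruthenacyclobutane, and cycloreversion releases the cycloalkene and Ru=CH2, loss of ethene from the sparged solution making the closure irreversible (Chauvin mechanism). The closest known reaction type is the ring-closing olefin metathesis macrocyclisation of alpha,omega-dienes having an allylarene terminus to bridged diaryl ether and biaryl cyclophanes of 14 to 22 ring atoms. The one ring formed is the 20-membered macrocycle (three atoms of ring A, the ether oxygen, four atoms of ring B, twelve chain carbons), closed end to end, the new C=C between the second and third chain carbons counted from ring B lying inside the ring. No stereocentre is formed, and the E/Z ratio of the new alkene is immaterial because step 4 saturates it. The step needs cyclisation to outrun acyclic diene metathesis oligomerisation, which the 1 mM concentration and the bent diaryl ether hinge of the diene (meta chain on ring A, para allyl group on ring B) should secure; it also needs the allyl double bond not to migrate into conjugation before closure, since that would lead to a ring-contracted 19-membered alkene by loss of propene, and the hydride scavenger 1,4-benzoquinone and the mild temperature should prevent this. All oxygen functions of the diene are ethers, so nothing in the substrate should bind or decompose the catalyst.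

Step 4
Reactants: 7 tri-O-methyl macrocyclic alkene (ring B–CH2–CH=CH–(CH2)9–ring A; E/Z mixture)
Product: 8 tri-O-methyl ether of the target (ring B–(CH2)12–ring A; saturated 20-membered macrocycle)
Conditions: H2 (1 atm), Pd/C, EtOAc, 25 °C
Reagents that add atoms: none
Why: Heterogeneous catalytic hydrogenation of the unhindered 1,2-disubstituted macrocyclic alkene, under which both geometric isomers should converge on one product while the aryl methyl ethers and the diaryl ether, which have no benzylic C–O bond, stay untouched.

Step 5
Reactants: 8 tri-O-methyl ether of the target (ring B–(CH2)12–ring A; saturated 20-membered macrocycle)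
Product: 9 target CNP0314249.0 (ring B–(CH2)12–ring A; macrocyclic triphenol)
Conditions: BBr3 (6 equiv), CH2Cl2, −78 °C to 25 °C; then ice-water, 0 °C, under argon
Reagents that add atoms: none
Why: Lewis acid ether cleavage by BBr3, in which each methoxy oxygen binds boron and bromide attacks the methyl carbon by SN2, whereas the diaryl ether has no sp3 carbon for such attack and should survive, and hydrolysis of the aryl borates on work-up frees the three phenols.

**Compound list**

1 | 4-allyl-2,6-dimethoxyphenol | C=CCc1cc(OC)c(O)c(OC)c1 | starting material
2 | 3,5-dibromoanisole (1,3-dibromo-5-methoxybenzene) | COc1cc(Br)cc(Br)c1 | starting material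
3 | 5-allyl-2-(3-bromo-5-methoxyphenoxy)-1,3-dimethoxybenzene | C=CCc1cc(OC)c(Oc2cc(Br)cc(OC)c2)c(OC)c1 | intermediate
4 | 11-bromoundec-1-ene | C=CCCCCCCCCCBr | starting material
5 | undec-10-enylzinc bromide (not isolated) | C=CCCCCCCCCC[Zn]Br | intermediate
6 | 5-allyl-1,3-dimethoxy-2-[3-methoxy-5-(undec-10-en-1-yl)phenoxy]benzene | C=CCc1cc(OC)c(Oc2cc(OC)cc(CCCCCCCCCC=C)c2)c(OC)c1 | intermediate
7 | tri-O-methyl macrocyclic alkene (ring B–CH2–CH=CH–(CH2)9–ring A; E/Z mixture) | COc1cc2cc(c1)Oc1c(OC)cc(cc1OC)CC=CCCCCCCCCC2 | intermediate
8 | tri-O-methyl ether of the target (ring B–(CH2)12–ring A; saturated 20-membered macrocycle) | COc1cc2cc(c1)Oc1c(OC)cc(cc1OC)CCCCCCCCCCCC2 | intermediate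
9 | target CNP0314249.0 (ring B–(CH2)12–ring A; macrocyclic triphenol) | Oc1cc2cc(c1)Oc1c(O)cc(cc1O)CCCCCCCCCCCC2 | target

**Count**

Total steps: 5. Longest linear sequence: 5 steps (1 → 3 → 6 → 7 → 8 → 9).

**Steps most likely to fail**

Step 3. The diene may oligomerise by acyclic diene metathesis instead of cyclising. The allyl double bond may also migrate before closure, which would give ring-contracted homologues. The fallback sets out from 6 and forms the same C=C by reductive carbonyl coupling instead of metathesis. Both terminal alkenes of 6 are cleaved (OsO4 cat., NaIO4, 2,6-lutidine, dioxane–water, 25 °C) to the dialdehyde 10-{3-[2,6-dimethoxy-4-(2-oxoethyl)phenoxy]-5-methoxyphenyl}decanal F1. F1 is used at once and closed by intramolecular McMurry coupling on low-valent titanium (TiCl3(DME)1.5, Zn(Cu), DME, reflux, syringe-pump addition). This should give alkene 7, where the route is rejoined.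

Step 1. The C–O coupling may be slow because the phenol oxygen sits between two methoxy groups. A second arylation of the dibromide or oxidative dimerisation of the electron-rich phenol may compete. The fallback sets out from 2 and replaces the copper-catalysed halide coupling by an oxidative coupling at room temperature. Mono bromine–lithium exchange on 2 (n-BuLi, Et2O, −78 °C), trapping by B(OiPr)3 and acidic aqueous work-up should give (3-bromo-5-methoxyphenyl)boronic acid F2. Chan–Lam coupling of F2 and 1 (Cu(OAc)2, pyridine, 4 Å molecular sieves, CH2Cl2, air, 25 °C; divalent copper) should give 3, the C–Br bond staying untouched.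

Step 2. Beta-hydride elimination and chain walking in the alkylpalladium intermediate, palladium hydride-induced migration of the allyl double bond, or slow oxidative addition to the electron-rich bromide may erode the coupling. The fallback sets out from 3 and makes the aryl–alkyl bond by carbonyl addition and deoxygenation. Bromine–lithium exchange on 3 (n-BuLi, THF, −78 °C) and addition of the aryllithium to undec-10-enal should give the racemic benzylic alcohol 1-[3-(4-allyl-2,6-dimethoxyphenoxy)-5-methoxyphenyl]undec-10-en-1-ol F3. Ionic deoxygenation of F3 (Et3SiH, CF3CO2H, CH2Cl2, 0 °C) removes the hydroxyl group and its stereocentre and should give 6.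

**Further compounds**

F1 | step 3 | 10-{3-[2,6-dimethoxy-4-(2-oxoethyl)phenoxy]-5-methoxyphenyl}decanal | O=CCc1cc(OC)c(Oc2cc(OC)cc(CCCCCCCCCC=O)c2)c(OC)c1
F2 | step 1 | (3-bromo-5-methoxyphenyl)boronic acid | COc1cc(Br)cc(B(O)O)c1
F3 | step 2 | 1-[3-(4-allyl-2,6-dimethoxyphenoxy)-5-methoxyphenyl]undec-10-en-1-ol (racemic) | C=CCc1cc(OC)c(Oc2cc(OC)cc(C(O)CCCCCCCCC=C)c2)c(OC)c1
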